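**Plan**

1. Retrosynthesis: cut first the two side-chain ester C–O bonds (acetate at the allylic CH2, angelate at C3), then the C3–H bond (carbinol back to ketone), then the exocyclic C2–C(alkenyl) bond, and last O1–C2 of the five-membered ring, which leads to 4,6-diacetylresorcinol.
2. Enabling feature: C2 lies between ring oxygen O1 and the C3 carbinol. With C3 raised to the ketone, the O1–C2–C3 unit of the dihydrofuran ring is a benzofuran-3(2H)-one whose enolate is an aromatic 3-oxidobenzofuran, so C2 is a soft carbon nucleophile and stays configurationally labile after coupling.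
3. Forward: the benzene ring is bought fully substituted; the furanone ring closes by 5-exo-tet O-alkylation; the C3 side chain is joined at C2 by Pd-catalysed enolate alkenylation with a 2-bromoallyl silyl ether (silyl, not acetate: no allylic ester for Pd(0), no free CH2OH to close onto the C3 ketone).
4. Stereochemistry: the target is the 2,3-cis (2R,3R) isomer. Both centres are set together by one Ru/(S,S)-TsDPEN transfer hydrogenation with dynamic kinetic resolution of the C2-labile ketone (catalyst gives 3R, hydride anti to the C2 group gives cis); the Z-alkene is bought as angelic anhydride and kept by a catalyst-free alkoxide acylation.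
5. End game: the helpers leave again (C3 carbonyl by the reduction, both silyl groups by fluoride), then the primary allylic alcohol is acetylated beside the acetyl-chelated C6 phenol.

Key step: step 5

Assumption: compounds 1, 5 and 11 are taken as purchasable.

**Route**

Step 1
Reactants: 1 4,6-diacetylresorcinol
Product: 2 1-(5-acetyl-2,4-dihydroxyphenyl)-2-bromoethan-1-one
Conditions: CuBr2 (2.0 equiv), EtOAc/CHCl3 (1:1), reflux
Reagents that add atoms: copper(II) bromide, Br[Cu]Br
Why: Copper(II) bromide α-bromination of an aryl methyl ketone through its copper enolate; the two acetyl groups of 1 are equivalent, so the stoichiometry should make the mono-bromide the main product (unreacted 1 recyclable), and the chelated, doubly acyl-deactivated ring should not be brominated.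

Step 2
Reactants: 2 1-(5-acetyl-2,4-dihydroxyphenyl)-2-bromoethan-1-one
Product: 3 5-acetyl-6-hydroxybenzofuran-3(2H)-one
Conditions: NaOAc (2 equiv), EtOH, reflux
Reagents that add atoms: none
Why: Intramolecular Williamson etherification (5-exo-tet) by the phenol ortho to the bromoacetyl group, the standard closure of a benzofuran-3(2H)-one; the other phenol is para to that side chain and cannot reach it.

Step 3
Reactants: 3 5-acetyl-6-hydroxybenzofuran-3(2H)-one
Product: 4 5-acetyl-6-[(triisopropylsilyl)oxy]benzofuran-3(2H)-one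
Conditions: TIPSCl (1.05 equiv), Et3N (1.1 equiv), DMAP (cat.), CH2Cl2, 0 °C
Reagents that add atoms: chlorotriisopropylsilane, CC(C)[Si](Cl)(C(C)C)C(C)C
Why: Silyl ether formation at the only OH: the C6 phenol (ortho to acetyl, para to the C3 carbonyl) is far more acidic than C2–H, so one equivalent of amine gives the phenoxide and leaves no base to enolise C2; TIPS is chosen to survive phosphate base, formic acid/triethylamine and a lithium alkoxide and still leave with fluoride.

Step 4
Reactants: 5 2-bromoprop-2-en-1-ol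
Product: 6 [(2-bromoprop-2-en-1-yl)oxy](tert-butyl)dimethylsilane
Conditions: TBSCl, imidazole, CH2Cl2, rt
Reagents that add atoms: tert-butylchlorodimethylsilane, CC(C)(C)[Si](C)(C)Cl
Why: Standard silylation of a primary alcohol; a silyl ether replaces the final acetate because Pd(0) would ionise a 2-bromoallyl ester to a π-allyl complex and deliver the CH2 terminus instead of the vinylic carbon.

Step 5
Reactants: 4 5-acetyl-6-[(triisopropylsilyl)oxy]benzofuran-3(2H)-one; 6 [(2-bromoprop-2-en-1-yl)oxy](tert-butyl)dimethylsilane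
Product: 9 racemic 5-acetyl-2-{3-[(tert-butyldimethylsilyl)oxy]prop-1-en-2-yl}-6-[(triisopropylsilyl)oxy]benzofuran-3(2H)-one, via potassium enolate 7 (not isolated), via potassium dienolate 8 (not isolated)
Conditions: Pd2(dba)3 (2.5 mol %), t-Bu3P·HBF4 (6 mol %), ground K3PO4 (2.2 equiv), 6 (1.05 equiv), PhMe, 60 °C; then cold pH 7 KH2PO4/K2HPO4 buffer, 0 °C; crude 9 carried on without silica chromatography
Reagents that add atoms: none
Why: Palladium-catalysed α-alkenylation of a ketone enolate, the alkenyl version of the Buchwald–Hartwig-type α-arylation known for ketones including benzofuran-3(2H)-ones: Pd(0)/t-Bu3P adds into the C(sp2)–Br bond of 6, phosphate converts 4 into the aromatic 3-oxidobenzofuran enolate 7, which binds palladium through C2, and C–C reductive elimination forms the C2–C(alkenyl) bond. The coupled ketone is more acidic than 4 and rests as the cross-conjugated dienolate 8, which the cold neutral quench should protonate kinetically at C2 to give the β,γ-unsaturated ketone 9. No ring is closed and no stereocentre is fixed: C2 is formed racemic and is left enolisable on purpose for the dynamic resolution in step 6. The step needs C2 over the acetyl CH3 (much higher acidity of the α-aryloxy, aromatic-enolate position; weak heterogeneous base), mono- over bis-alkenylation (8 is hindered and stabilised; 6 is nearly limiting), bond formation at the vinylic carbon and not at CH2 (a silyl ether gives no π-allyl complex), and no migration of the exocyclic double bond into conjugation with C3=O (buffered cold α-protonation, no silica).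

Step 6
Reactants: 9 racemic 5-acetyl-2-{3-[(tert-butyldimethylsilyl)oxy]prop-1-en-2-yl}-6-[(triisopropylsilyl)oxy]benzofuran-3(2H)-one
Product: 10 1-[(2R,3R)-2-{3-[(tert-butyldimethylsilyl)oxy]prop-1-en-2-yl}-3-hydroxy-6-[(triisopropylsilyl)oxy]-2,3-dihydro-1-benzofuran-5-yl]ethan-1-one (2,3-cis)
Conditions: RuCl[(S,S)-TsDPEN](p-cymene) (1 mol %), HCO2H/Et3N (5:2), EtOAc, 25 °C
Reagents that add atoms: none
Why: Noyori–Ikariya asymmetric transfer hydrogenation with dynamic kinetic resolution of an α-substituted benzo-fused ketone: C2 should epimerise through the 3-hydroxybenzofuran enol faster than reduction, the (S,S)-catalyst is expected to give the 3R carbinol (the spatial sense it shows with simple benzo-fused ketones) and hydride arrives anti to the C2 substituent, so the (2R)-ketone is the matched, replenished enantiomer and the cis-(2R,3R) alcohol should result; the α-aryloxy C3 ketone is expected to react well before the C5 acetyl, which is deactivated by its ortho and para oxygens and shielded by OTIPS.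

Step 7
Reactants: 10 the (2R,3R)-cis alcohol; 11 angelic anhydride [(2Z)-2-methylbut-2-enoic anhydride]
Product: 13 (2R,3R)-5-acetyl-2-{3-[(tert-butyldimethylsilyl)oxy]prop-1-en-2-yl}-6-[(triisopropylsilyl)oxy]-2,3-dihydro-1-benzofuran-3-yl (2Z)-2-methylbut-2-enoate, via lithium alkoxide 12 (not isolated)
Conditions: LiHMDS (1.05 equiv), THF, −78 °C; then 11 (1.3 equiv), −78 → 0 °C; aq. NH4Cl
Reagents that add atoms: none
Why: Acylation of a lithium alkoxide with a symmetrical anhydride (stereoconservative angeloylation): without DMAP or another nucleophilic catalyst the Z-angelate should not equilibrate to the E-tiglate, and the carbinol C–O bond is untouched, so C3 keeps its configuration.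

Step 8
Reactants: 13 the bis-silylated angelate
Product: 14 (2R,3R)-5-acetyl-6-hydroxy-2-(3-hydroxyprop-1-en-2-yl)-2,3-dihydro-1-benzofuran-3-yl (2Z)-2-methylbut-2-enoate
Conditions: HF·pyridine, pyridine, THF, 0 °C → rt
Reagents that add atoms: none
Why: Fluoride cleavage of both silyl ethers (aryl O–TIPS and primary O–TBS) under buffered, non-basic conditions, so that no alkoxide or phenoxide forms that could move the C3 acyl group or expel it through a quinone-methide pathway.

Step 9
Reactants: 14 the phenol/primary alcohol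
Product: 15 (2R,3R)-5-acetyl-2-[3-(acetyloxy)prop-1-en-2-yl]-6-hydroxy-2,3-dihydro-1-benzofuran-3-yl (2Z)-2-methylbut-2-enoate (target)
Conditions: AcCl (1.1 equiv), 2,4,6-collidine (2 equiv), CH2Cl2, −78 °C
Reagents that add atoms: acetyl chloride, CC(Cl)=O
Why: Chemoselective low-temperature O-acetylation of a primary alcohol with acetyl chloride and a hindered pyridine base; the only other OH is the C6 phenol, which is hydrogen-bonded to the C5 acetyl carbonyl and should not be acylated without a nucleophilic catalyst or phenoxide formation.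

**Compound list**

1 | 4,6-diacetylresorcinol | CC(=O)c1cc(C(C)=O)c(O)cc1O | starting material
2 | 1-(5-acetyl-2,4-dihydroxyphenyl)-2-bromoethan-1-one | CC(=O)c1cc(C(=O)CBr)c(O)cc1O | intermediate
3 | 5-acetyl-6-hydroxybenzofuran-3(2H)-one | O=C1COc2cc(O)c(C(C)=O)cc21 | intermediate
4 | 5-acetyl-6-[(triisopropylsilyl)oxy]benzofuran-3(2H)-one | O=C1COc2cc(O[Si](C(C)C)(C(C)C)C(C)C)c(C(C)=O)cc21 | intermediate
5 | 2-bromoprop-2-en-1-ol | C=C(Br)CO | starting material
6 | [(2-bromoprop-2-en-1-yl)oxy](tert-butyl)dimethylsilane | C=C(Br)CO[Si](C)(C)C(C)(C)C | intermediate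
7 | potassium 5-acetyl-6-[(triisopropylsilyl)oxy]benzofuran-3-olate (enolate of 4, not isolated) | [K+].[O-]c1coc2cc(O[Si](C(C)C)(C(C)C)C(C)C)c(C(C)=O)cc12 | intermediate
8 | potassium 5-acetyl-2-{3-[(tert-butyldimethylsilyl)oxy]prop-1-en-2-yl}-6-[(triisopropylsilyl)oxy]benzofuran-3-olate (dienolate of 9, not isolated) | [K+].[O-]c1c(C(=C)CO[Si](C)(C)C(C)(C)C)oc2cc(O[Si](C(C)C)(C(C)C)C(C)C)c(C(C)=O)cc12 | intermediate
9 | racemic 5-acetyl-2-{3-[(tert-butyldimethylsilyl)oxy]prop-1-en-2-yl}-6-[(triisopropylsilyl)oxy]benzofuran-3(2H)-one | C=C(CO[Si](C)(C)C(C)(C)C)C1Oc2cc(O[Si](C(C)C)(C(C)C)C(C)C)c(C(C)=O)cc2C1=O | intermediate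
10 | 1-[(2R,3R)-2-{3-[(tert-butyldimethylsilyl)oxy]prop-1-en-2-yl}-3-hydroxy-6-[(triisopropylsilyl)oxy]-2,3-dihydro-1-benzofuran-5-yl]ethan-1-one (cis) | C=C(CO[Si](C)(C)C(C)(C)C)[C@H]1Oc2cc(O[Si](C(C)C)(C(C)C)C(C)C)c(C(C)=O)cc2[C@H]1O | intermediate
11 | angelic anhydride, (2Z)-2-methylbut-2-enoic anhydride | C/C=C(/C)C(=O)OC(=O)/C(C)=C\C | starting material
12 | lithium alkoxide of 10 (not isolated) | [Li+].C=C(CO[Si](C)(C)C(C)(C)C)[C@H]1Oc2cc(O[Si](C(C)C)(C(C)C)C(C)C)c(C(C)=O)cc2[C@H]1[O-] | intermediate
13 | (2R,3R)-5-acetyl-2-{3-[(tert-butyldimethylsilyl)oxy]prop-1-en-2-yl}-6-[(triisopropylsilyl)oxy]-2,3-dihydro-1-benzofuran-3-yl (2Z)-2-methylbut-2-enoate | C=C(CO[Si](C)(C)C(C)(C)C)[C@H]1Oc2cc(O[Si](C(C)C)(C(C)C)C(C)C)c(C(C)=O)cc2[C@H]1OC(=O)/C(C)=C\C | intermediate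
14 | (2R,3R)-5-acetyl-6-hydroxy-2-(3-hydroxyprop-1-en-2-yl)-2,3-dihydro-1-benzofuran-3-yl (2Z)-2-methylbut-2-enoate | C=C(CO)[C@H]1Oc2cc(O)c(C(C)=O)cc2[C@H]1OC(=O)/C(C)=C\C | intermediate
15 | (2R,3R)-5-acetyl-2-[3-(acetyloxy)prop-1-en-2-yl]-6-hydroxy-2,3-dihydro-1-benzofuran-3-yl (2Z)-2-methylbut-2-enoate | C=C(COC(C)=O)[C@H]1Oc2cc(O)c(C(C)=O)cc2[C@H]1OC(=O)/C(C)=C\C | target

**Step count and risks**

Total steps: 9. Longest linear sequence: 8 steps (1 → 2 → 3 → 4 → 9 → 10 → 13 → 14 → 15; step 4 prepares the side-chain partner).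

Steps most likely to fail:

1. Step 5. The exocyclic double bond may migrate into conjugation with the C3 carbonyl (γ-protonation of the dienolate or base-mediated equilibration). A second alkenylation at C2 may also occur, or reductive elimination from the stabilised aromatic enolate may be slow enough for β-silyloxy elimination of the alkenylpalladium to compete. The fallback moves the coupling to the aromatic oxidation level with reversed polarity. From 4, bromination at C2 (PhNMe3Br3, THF, 0 °C) should give 5-acetyl-2-bromo-6-[(triisopropylsilyl)oxy]benzofuran-3(2H)-one F1. Enol acetylation (Ac2O, Et3N) should give the aromatic 5-acetyl-2-bromo-6-[(triisopropylsilyl)oxy]benzofuran-3-yl acetate F2. From 6, Miyaura borylation (B2pin2, PdCl2(dppf), KOPh, PhMe) should give tert-butyldimethyl{[2-(4,4,5,5-tetramethyl-1,3,2-dioxaborolan-2-yl)prop-2-en-1-yl]oxy}silane F3. Suzuki–Miyaura coupling of F2 with F3 (PdCl2(dppf), anhydrous K3PO4, dioxane) forms the same C2–C bond as an sp2–sp2 bond and should give 5-acetyl-2-{3-[(tert-butyldimethylsilyl)oxy]prop-1-en-2-yl}-6-[(triisopropylsilyl)oxy]benzofuran-3-yl acetate F4, in which the double bond cannot migrate. Aminolysis of the enol acetate (morpholine, THF, 0 °C, then cold pH 7 buffer) releases the enol, which ketonises at C2 and rejoins the route at 9 just before step 6.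

2. Step 6. The C5 acetyl group may be reduced in competition, C2 may epimerise too slowly for the resolution to be dynamic, or the double bond may drift into conjugation in the amine/formic acid medium. The fallback separates diastereocontrol from enantiocontrol. From 9, NaBH4 in THF/MeOH at −78 °C (hydride anti to the C2 substituent; the α-aryloxy ketone reacts before the acetyl) should give the racemic cis-alcohol F5. Lipase-catalysed kinetic resolution (Burkholderia cepacia lipase, vinyl acetate, MTBE) is expected by the Kazlauskas rule to acetylate the (2S,3S)-enantiomer to the (2S,3S)-acetate F6 and leave the (2R,3R)-alcohol, which rejoins the route at 10.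

3. Step 7. The angelate may isomerise to the tiglate (Z → E) under the basic conditions, the hindered cis-carbinol may acylate slowly, or the benzylic C3 oxygen function may be lost toward the aromatic benzofuran. The fallback makes the Z double bond after the ester bond. From 10, DCC/DMAP esterification with 2-[bis(2,2,2-trifluoroethoxy)phosphoryl]propanoic acid should give the phosphonopropionate ester F7. Still–Gennari olefination (KHMDS, 18-crown-6, THF, −78 °C, acetaldehyde) should then give the (2Z)-2-methylbut-2-enoate and rejoin the route at 13.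

Further compounds
F1 | step 5 | 5-acetyl-2-bromo-6-[(triisopropylsilyl)oxy]benzofuran-3(2H)-one | O=C1C(Br)Oc2cc(O[Si](C(C)C)(C(C)C)C(C)C)c(C(C)=O)cc21
F2 | step 5 | 5-acetyl-2-bromo-6-[(triisopropylsilyl)oxy]benzofuran-3-yl acetate | CC(=O)Oc1c(Br)oc2cc(O[Si](C(C)C)(C(C)C)C(C)C)c(C(C)=O)cc12
F3 | step 5 | tert-butyldimethyl{[2-(4,4,5,5-tetramethyl-1,3,2-dioxaborolan-2-yl)prop-2-en-1-yl]oxy}silane | C=C(CO[Si](C)(C)C(C)(C)C)B1OC(C)(C)C(C)(C)O1
F4 | step 5 | 5-acetyl-2-{3-[(tert-butyldimethylsilyl)oxy]prop-1-en-2-yl}-6-[(triisopropylsilyl)oxy]benzofuran-3-yl acetate | C=C(CO[Si](C)(C)C(C)(C)C)c1oc2cc(O[Si](C(C)C)(C(C)C)C(C)C)c(C(C)=O)cc2c1OC(C)=O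
F5 | step 6 | racemic cis-alcohol, 1:1 mixture of (2R,3R)- and (2S,3S)-1-[2-{3-[(tert-butyldimethylsilyl)oxy]prop-1-en-2-yl}-3-hydroxy-6-[(triisopropylsilyl)oxy]-2,3-dihydro-1-benzofuran-5-yl]ethan-1-one | C=C(CO[Si](C)(C)C(C)(C)C)[C@H]1Oc2cc(O[Si](C(C)C)(C(C)C)C(C)C)c(C(C)=O)cc2[C@H]1O.C=C(CO[Si](C)(C)C(C)(C)C)[C@@H]1Oc2cc(O[Si](C(C)C)(C(C)C)C(C)C)c(C(C)=O)cc2[C@@H]1O
F6 | step 6 | (2S,3S)-5-acetyl-2-{3-[(tert-butyldimethylsilyl)oxy]prop-1-en-2-yl}-6-[(triisopropylsilyl)oxy]-2,3-dihydro-1-benzofuran-3-yl acetate | C=C(CO[Si](C)(C)C(C)(C)C)[C@@H]1Oc2cc(O[Si](C(C)C)(C(C)C)C(C)C)c(C(C)=O)cc2[C@@H]1OC(C)=O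
F7 | step 7 | (2R,3R)-5-acetyl-2-{3-[(tert-butyldimethylsilyl)oxy]prop-1-en-2-yl}-6-[(triisopropylsilyl)oxy]-2,3-dihydro-1-benzofuran-3-yl 2-[bis(2,2,2-trifluoroethoxy)phosphoryl]propanoate | C=C(CO[Si](C)(C)C(C)(C)C)[C@H]1Oc2cc(O[Si](C(C)C)(C(C)C)C(C)C)c(C(C)=O)cc2[C@H]1OC(=O)C(C)P(=O)(OCC(F)(F)F)OCC(F)(F)F
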